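Early in Thursday's run Z reads 0% at 0.200 h and 11% at 0.333 h, which reads as a lag (induction period); each reading carries a scatter of 1.5 percentage points. So something may stand between J and Z. Q is the catalyst; X holds two J.

| setting | Thursday's | beta | alpha | theta |
|---|---|---|---|---|
| J | 30 mM | 20 mM | 20 mM | 20 mM |
| D | 0.80 equiv | 0.800 equiv | 1.00 equiv | 1.40 equiv |
| Q | 0.1 mol% | 0.1 mol% | 0.1 mol% | 0.1 mol% |
| remark | run made earlier |  |  |  |
| time |  | 4.0 h | 4.0 h | 4.0 h |

- Thursday's (time / h: Z / %): 0.200: 0; 0.333: 11; 0.500: 16; 0.833: 23; 1.33: 34; 2.50: 49

(standard deviation of a reading: 1.5 percentage points)

- a species is counted by the J in it: one X counts as two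
- the earlier runs were read with a standard deviation of 1.5 percentage points
- no earlier run changes the charge of Q; that part of a forecast is a guess

* which of the two there is more of at the end, counted by the J in each, beta (Z / X)
* which of the two there is more of at the end, counted by the J in each, alpha (Z / X)
* which of the two there is more of at the end, counted by the J in each, theta (Z / X)
* final Z, as a percentage of the J charged, in beta
* final Z, as a percentage of the J charged, in alpha
* final Z, as a percentage of the J charged, in theta

A bench rule of thumb: if each step joins two partners and equivalents and loading stay the same, the percentage turned over per hour scales with the concentration of J. Beta shares Thursday's recipe at a lower concentration, so its clock runs slower: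

T = 4.0 h × 20 mM / 30 mM = 2.67 h

This T is the Thursday-equivalent time: the moment on Thursday's curve that a flask of the same recipe reaches. For beta it lies just past Thursday's last reading, so the last slope is carried forward, as my own reckoning:

Z = 49% + slope × (T − 2.50 h) = 51.1%

The rule has two borders. The concentration ratio is 0.667, and a step with a third dissolved partner would run on its square, 0.444. That step's T in beta would be 1.78 h, and the lag leaves such a step open. Also, T holds the equivalents: theta carries 1.75 times Thursday's D per J, and Thursday's single recipe shows nothing of what that buys.

The forecast gives Z of 48%, 56% and 70% in beta, alpha and theta, with Z, Z and Z the larger. Its beta stands below my reckoning, and it says “I shade these down slightly because some J may go to X”.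

The flasks give Z of 45.4%, 50.0% and 53.0% in beta, alpha and theta, against X of 32.1%, 35.3% and 39.3%.

    J + Q → Q + L (k = 8.10 /M/s)
    D + Q + L → Q + Z (k = 1200 /M²/s)
    J + Z → X (k = 0.0100 /M/s)

In theta at 4.00 h, the half-life of J by J + Z → X is 1.8 h, shorter than the 9.8 h half-life of D by D + Q + L → Q + Z. Theta then holds 48.1% of its D beside 3.61% of its J. Beta, at T = 2.67 h, gives 45.4%, under the reckoned 51.1%. The neighbour of theta with 5.0 mM of J keeps theta's recipe, so it differs from Thursday's in D per J; its T = 0.667 h falls between Thursday's readings of 16% and 23%, yet it ends with Z at 9.75% and the intermediate L at 32.4%.

(The data are calculated with constants of no real substance; noise was put on by code.)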